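**Retrosynthetic overview**
1. Agelasidine C ⇒ diterpenyl allylic bromide 13 + hypotaurocyamine 15 (sulfinate S‑alkylation, last step).
2. Ring C(Me)=CH ⇒ α‑quaternary ketone 10 (enol triflate, then Fe‑catalysed methylation).
3. Key C(quaternary)–CH2 bond ⇒ tertiary α‑bromoketone 4 + homoallylic alcohol 9, joined by a visible‑light SH2 radical coupling that sets the quaternary centre anti to the existing ring methyl.
4. 4 ⇐ (R)‑pulegone (α′‑methylation, retro‑aldol, bromination); 9 ⇐ geraniol (TBS, C8 oxidation, Wittig, hydroboration).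
5. The only ring is bought intact in pulegone; no ring‑forming step.

Assumption: the target is isolated as the neutral guanidine drawn (free base after basic work‑up). The C2/C6 epimer mixtures in 2–4 are carried as such because that carbon is planarised in step 8.

**Route**

Step 1
Reactants: 1 (R)‑(+)‑pulegone
Product: 2 (5R)‑5,6‑dimethyl‑2‑(propan‑2‑ylidene)cyclohexan‑1‑one (C6 epimers)
Conditions: LDA, THF, −78 °C; MeI, −78 → −20 °C
Reagents that add atoms: iodomethane, CI
Why: Kinetic α′‑deprotonation of the enone (the other α‑carbon is sp2) gives the cross‑conjugated enolate, which is methylated by SN2 enolate alkylation; C5 is untouched and the C6 configuration is erased later.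

Step 2
Reactants: 2
Product: 3 (3R)‑2,3‑dimethylcyclohexan‑1‑one (C2 epimers)
Conditions: 6 M aq. HCl, reflux, acetone distilled off
Reagents that add atoms: none (water is consumed but its oxygen leaves in acetone)
Why: Acid‑catalysed conjugate hydration and retro‑aldol removes the isopropylidene blocking group; the β‑stereocentre C3 is not epimerisable.

Step 3
Reactants: 3
Product: 4 (3R)‑2‑bromo‑2,3‑dimethylcyclohexan‑1‑one (C2 epimers; used crude and cold)
Conditions: Br2 (1.0 equiv), AcOH, 10–15 °C
Reagents that add atoms: bromine, BrBr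
Why: Acid‑catalysed α‑bromination proceeds through the more substituted enol and gives the tertiary bromide; C3 is unaffected.

Step 4
Reactants: 5 geraniol
Product: 6 geranyl TBS ether, tert‑butyl{[(2E)‑3,7‑dimethylocta‑2,6‑dien‑1‑yl]oxy}dimethylsilane
Conditions: TBSCl, imidazole, DMF, rt
Reagents that add atoms: TBSCl, CC(C)(C)[Si](C)(C)Cl
Why: Standard silylation gives a base‑stable mask for the allylic alcohol that later becomes the sulfone site.

Step 5 (telescoped, counted as one step)
Reactants: 6
Product: 7 (2E,6E)‑8‑[(tert‑butyldimethylsilyl)oxy]‑2,6‑dimethylocta‑2,6‑dienal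
Conditions: SeO2 (cat.), t‑BuOOH, salicylic acid (cat.), CH2Cl2, rt; crude alcohol/aldehyde mixture then MnO2, CH2Cl2
Reagents that add atoms: tert‑butyl hydroperoxide, CC(C)(C)OO (oxygen delivered via SeO2, O=[Se]=O)
Why: SeO2 allylic oxidation (ene, then [2,3]) is selective for the (E)‑methyl of the electron‑rich terminal olefin, and MnO2 converges the mixture to the (E)‑enal.

Step 6
Reactants: 7
Product: 8 tert‑butyl{[(2E,6E)‑3,7‑dimethylnona‑2,6,8‑trien‑1‑yl]oxy}dimethylsilane
Conditions: Ph3PCH3Br, KHMDS, THF, −78 → 0 °C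
Reagents that add atoms: methyltriphenylphosphonium bromide, C[P+](c1ccccc1)(c1ccccc1)c1ccccc1.[Br-]
Why: Wittig methylenation of the enal; the existing trisubstituted E‑olefins are not touched.

Step 7
Reactants: 8
Product: 9 (3E,7E)‑9‑[(tert‑butyldimethylsilyl)oxy]‑3,7‑dimethylnona‑3,7‑dien‑1‑ol
Conditions: Sia2BH, THF, 0 °C; then NaOH, H2O2
Reagents that add atoms: hydrogen peroxide, OO
Why: The bulky dialkylborane hydroborates only the monosubstituted terminal alkene of the diene (anti‑Markovnikov hydroboration–oxidation), as in the classical geranial‑to‑homogeraniol sequence.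

Step 8 (key step)
Reactants: 4 (1.5 equiv) and 9
Product: 10 (2S,3R)‑2‑[(3E,7E)‑9‑{[tert‑butyl(dimethyl)silyl]oxy}‑3,7‑dimethylnona‑3,7‑dien‑1‑yl]‑2,3‑dimethylcyclohexan‑1‑one
Conditions: 9, N‑aryl benzoxazolium BF4 (NHC precursor, 1.1 equiv), pyridine, MTBE, rt; then 4, [Ir(ppy)2(dtbbpy)]PF6 (1 mol %), Fe(OEP)Cl (5 mol %), K2HPO4, MTBE/DMSO, 450 nm LEDs, rt
Reagents that add atoms: none (the activator removes the hydroxyl oxygen; bromide is lost)
Why: Proposed new method: a redox‑neutral SH2 "radical‑sorting" C(sp3)–C(sp3) coupling in which excited Ir(III) oxidises the in situ NHC–alcohol adduct of 9 (deprotonation and β‑scission release the primary homoallylic radical, which Fe(II) porphyrin traps as a primary alkyl–Fe(III)), the resulting Ir(II) reduces 4 to the planar tertiary α‑keto radical, and this radical, too hindered to bind iron, attacks the Fe–CH2 carbon by SH2 on the face anti to the pseudoaxial C3 methyl (the same facial bias as alkylation of 2,3‑dimethylcyclohexanone enolates), giving the (2S) quaternary centre with the two methyls cis; the closest known chemistry is SH2 radical‑sorting coupling of unstabilised tertiary radicals with primary alkyl–metal intermediates combined with NHC‑mediated deoxygenative radical generation from alcohols, not yet shown for tertiary α‑keto radicals or for diastereoselective cases.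

Step 9
Reactants: 10
Product: 11 (5R,6S)‑6‑[(3E,7E)‑9‑{[tert‑butyl(dimethyl)silyl]oxy}‑3,7‑dimethylnona‑3,7‑dien‑1‑yl]‑5,6‑dimethylcyclohex‑1‑en‑1‑yl trifluoromethanesulfonate
Conditions: KHMDS, THF, −78 °C; PhNTf2
Reagents that add atoms: N‑phenyl‑bis(trifluoromethanesulfonimide), O=S(=O)(N(c1ccccc1)S(=O)(=O)C(F)(F)F)C(F)(F)F
Why: Only C6 is enolisable (the other α‑carbon is quaternary), so enolate O‑triflation is regiospecific and cannot epimerise either stereocentre.

Step 10
Reactants: 11
Product: 12 tert‑butyldimethyl{[(2E,6E)‑3,7‑dimethyl‑9‑[(1S,6R)‑1,2,6‑trimethylcyclohex‑2‑en‑1‑yl]nona‑2,6‑dien‑1‑yl]oxy}silane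
Conditions: MeMgBr, Fe(acac)3 (5 mol %), THF/NMP, −30 °C
Reagents that add atoms: methylmagnesium bromide, C[Mg]Br
Why: Iron‑catalysed Kumada‑type coupling of a hindered alkenyl triflate installs the ring methyl and fixes the trisubstituted ring olefin; the silyl ether and isolated olefins are inert.

Step 11
Reactants: 12
Product: 13 (1S,6R)‑1‑[(3E,7E)‑9‑bromo‑3,7‑dimethylnona‑3,7‑dien‑1‑yl]‑1,2,6‑trimethylcyclohex‑2‑ene
Conditions: Ph3PBr2, CH2Cl2, 0 °C → rt
Reagents that add atoms: dibromotriphenylphosphorane, BrP(Br)(c1ccccc1)(c1ccccc1)c1ccccc1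
Why: Appel‑type direct conversion of the primary allylic silyl ether to the bromide (oxyphosphonium, then SN2) under non‑acidic conditions keeps the E‑geometry.

Step 12
Reactants: 14 hypotaurine (2‑aminoethanesulfinic acid)
Product: 15 hypotaurocyamine (2‑guanidinoethanesulfinic acid, zwitterion)
Conditions: 1H‑pyrazole‑1‑carboxamidine·HCl, Na2CO3, H2O, rt
Reagents that add atoms: 1H‑pyrazole‑1‑carboxamidine hydrochloride, NC(=N)n1cccn1.Cl
Why: Amidine transfer (guanylation) to the primary amine; the sulfinate is inert under these conditions.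

Step 13
Reactants: 13 and 15
Product: 16 agelasidine C
Conditions: DMF/H2O, rt; then aq. NaOH work‑up to the free base
Reagents that add atoms: none
Why: SN2 S‑alkylation of the soft sulfinate at the primary allylic bromide gives the sulfone with the E‑olefin retained; the protonated guanidine is non‑nucleophilic and no stereocentre is involved.

**Compound list**
1 | (R)‑(+)‑pulegone | C[C@@H]1CCC(=C(C)C)C(=O)C1 | starting material
2 | (5R)‑5,6‑dimethyl‑2‑(propan‑2‑ylidene)cyclohexan‑1‑one (C6 epimers) | C[C@@H]1CCC(=C(C)C)C(=O)C1C | intermediate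
3 | (3R)‑2,3‑dimethylcyclohexan‑1‑one (C2 epimers) | C[C@@H]1CCCC(=O)C1C | intermediate
4 | (3R)‑2‑bromo‑2,3‑dimethylcyclohexan‑1‑one (C2 epimers) | C[C@@H]1CCCC(=O)C1(C)Br | intermediate
5 | geraniol | CC(C)=CCC/C(C)=C/CO | starting material
6 | geranyl TBS ether | CC(C)=CCC/C(C)=C/CO[Si](C)(C)C(C)(C)C | intermediate
7 | (2E,6E)‑8‑(TBSO)‑2,6‑dimethylocta‑2,6‑dienal | O=C/C(C)=C/CC/C(C)=C/CO[Si](C)(C)C(C)(C)C | intermediate
8 | (2E,6E)‑3,7‑dimethylnona‑2,6,8‑trien‑1‑yl TBS ether | C=C/C(C)=C/CC/C(C)=C/CO[Si](C)(C)C(C)(C)C | intermediate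
9 | (3E,7E)‑9‑(TBSO)‑3,7‑dimethylnona‑3,7‑dien‑1‑ol | OCC/C(C)=C/CC/C(C)=C/CO[Si](C)(C)C(C)(C)C | intermediate
10 | (2S,3R)‑2‑[(3E,7E)‑9‑(TBSO)‑3,7‑dimethylnona‑3,7‑dien‑1‑yl]‑2,3‑dimethylcyclohexan‑1‑one | O=C1CCC[C@@H](C)[C@]1(C)CC/C(C)=C/CC/C(C)=C/CO[Si](C)(C)C(C)(C)C | intermediate
11 | (5R,6S)‑enol triflate of 10 | FC(F)(F)S(=O)(=O)OC1=CCC[C@@H](C)[C@]1(C)CC/C(C)=C/CC/C(C)=C/CO[Si](C)(C)C(C)(C)C | intermediate
12 | (2E,6E)‑3,7‑dimethyl‑9‑[(1S,6R)‑1,2,6‑trimethylcyclohex‑2‑en‑1‑yl]nona‑2,6‑dien‑1‑yl TBS ether | CC1=CCC[C@@H](C)[C@]1(C)CC/C(C)=C/CC/C(C)=C/CO[Si](C)(C)C(C)(C)C | intermediate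
13 | (1S,6R)‑1‑[(3E,7E)‑9‑bromo‑3,7‑dimethylnona‑3,7‑dien‑1‑yl]‑1,2,6‑trimethylcyclohex‑2‑ene | CC1=CCC[C@@H](C)[C@]1(C)CC/C(C)=C/CC/C(C)=C/CBr | intermediate
14 | hypotaurine | NCCS(=O)O | starting material
15 | hypotaurocyamine | NC(N)=NCCS(=O)O | intermediate
16 | agelasidine C | CC1=CCC[C@@H](C)[C@]1(C)CC/C(C)=C/CC/C(C)=C/CS(=O)(=O)CCN=C(N)N | target

**Step count**
Total: 13 steps. Longest linear sequence: 9 steps (geraniol → 6 → 7 → 8 → 9 → 10 → 11 → 12 → 13 → 16).

**Three steps most likely to fail**
1. Step 8 (proposed new SH2 coupling). Risks: over‑reduction of the α‑keto radical to the debrominated ketone, HBr loss from 4 to the achiral enone, sluggish SH2 by a stabilised radical, and modest diastereoselectivity. Fallback (known chemistry): two‑electron enolate alkylation. Make the thermodynamic TMS enol ether of 3 (TMSCl, Et3N, DMF, heat), regenerate the lithium enolate with MeLi, and alkylate with the iodide of 9 (I2, PPh3, imidazole) in THF/DMPU; this is the classical trans‑to‑3‑methyl alkylation and gives 10 at a cost of two extra steps.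
2. Step 5 (SeO2 oxidation at C8). Risks: moderate yield, over‑oxidation and partial silyl loss. Fallback: reach 9 without allylic oxidation. Ene‑type chlorination of 6 (Ca(OCl)2/CO2) gives the 6‑chloro‑7‑methylene isomer; Cu‑catalysed anti‑SN2′ substitution with (i‑PrO)Me2SiCH2MgCl followed by Tamao oxidation gives 9 and replaces steps 5–7.
3. Step 13 (sulfinate alkylation with an unprotected guanidine). Risks: O‑alkylation followed by [2,3] shift to the tertiary sulfone, poor mutual solubility, and difficult purification. Fallback: thioether route. Alkylate N‑Boc‑cysteamine with 13, oxidise the sulfide to the sulfone (ammonium molybdate/H2O2), remove Boc (TFA), and guanylate the amine with 1H‑pyrazole‑1‑carboxamidine.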